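**Strategy.** Ring A is a β-resorcylate whose substituents (depside carbonyl on C1, hydroxyls on C2 and C4, pentyl on C6) alternate exactly as the carbonyls of a 3,5,7-trioxododecanoyl chain, so the route disconnects the ring A C1–C6 bond. The open-chain precursor is the aryl triketo ester in which the depside C(=O)–O bond to O4 of ring B already exists. It comes from capture of an acylketene, released from a diketo-dioxinone, by benzyl 2,4-dihydroxy-6-propylbenzoate, whose chelated 2-hydroxyl needs no protection. One amine-mediated aldol condensation of chain C2 onto the C7 ketone closes and aromatizes ring A. Hydrogenolysis of the single benzyl ester ends the synthesis.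

Key step: step 6

Remark: 12 is drawn in its all-keto form but should exist as a mixture of keto–enol tautomers; aldol 13 should form as a mixture of diastereomers whose stereocenters vanish on aromatization, and the target has no stereocenter.

**Step 1**
Reactants: 1 2,2,6-trimethyl-4H-1,3-dioxin-4-one; 2 acetyl chloride
Product: 4 2,2-dimethyl-6-(2-oxopropyl)-4H-1,3-dioxin-4-one, via lithium dienolate 3 (not isolated)
Conditions: LiN(SiMe3)2 (1.0 equiv), THF, −78 °C; then 2 (0.5 equiv), −78 °C; aq. NH4Cl
Reagents that add atoms: none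
Why: Kinetic deprotonation of the 6-methyl group gives the lithium dienolate, which is C-acylated at its γ-carbon by the acid chloride (vinylogous Claisen-type acylation), the excess dienolate absorbing the acidic proton of the β-keto product while unreacted 1 is recovered.

**Step 2**
Reactants: 4 2,2-dimethyl-6-(2-oxopropyl)-4H-1,3-dioxin-4-one; 5 hexanoyl chloride
Product: 7 2,2-dimethyl-6-(2,4-dioxononyl)-4H-1,3-dioxin-4-one, via dilithium dianion 6 (not isolated)
Conditions: LiN(iPr)2 (2.1 equiv), THF, −78 °C; then 5 (0.5 equiv), −78 to −40 °C; aq. NH4Cl, then 1 M HCl to pH 3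
Reagents that add atoms: none
Why: Double deprotonation gives the 1,3-dianion, whose terminal and least stabilized carbanion is the most nucleophilic site and is acylated by the acid chloride (γ-acylation of a β-dicarbonyl dianion), the excess dianion serving as base for the more acidic product.

**Step 3**
Reactants: 8 5-propylbenzene-1,3-diol (divarinol)
Product: 9 2,4-dihydroxy-6-propylbenzoic acid
Conditions: MeOMgOCO2Me (2 M in DMF, 3 equiv), 120 °C, N2; then 2 M HCl, 0 °C
Reagents that add atoms: magnesium methyl carbonate MeOMgOCO2Me, COC(=O)O[Mg]OC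
Why: Magnesium-chelate-directed ortho-carboxylation of the resorcinol (Kolbe–Schmitt-type carboxylation) should place the carboxyl group at C4, ortho to one hydroxyl and para to the other, as is usual for 5-alkylresorcinols, and cold acidification avoids decarboxylation of the β-resorcylic acid.

**Step 4**
Reactants: 9 2,4-dihydroxy-6-propylbenzoic acid
Product: 10 benzyl 2,4-dihydroxy-6-propylbenzoate
Conditions: BnBr (1.05 equiv), KHCO3 (1.1 equiv), DMF, rt
Reagents that add atoms: benzyl bromide, BrCc1ccccc1
Why: Bicarbonate deprotonates only the carboxylic acid, so the carboxylate alone is alkylated (SN2 O-alkylation of a carboxylate) while both phenols stay protonated.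

**Step 5**
Reactants: 7 2,2-dimethyl-6-(2,4-dioxononyl)-4H-1,3-dioxin-4-one; 10 benzyl 2,4-dihydroxy-6-propylbenzoate
Product: 12 benzyl 2-hydroxy-6-propyl-4-[(3,5,7-trioxododecanoyl)oxy]benzoate, via acylketene 11 (not isolated)
Conditions: 10 (1.2 equiv), PhMe (0.2 M), 100–110 °C, N2 sweep to remove acetone, 1 h; concentrate, crude 12 used directly
Reagents that add atoms: none
Why: Retro-Diels–Alder fragmentation of the dioxinone releases acetone and the acylketene, which should be captured by the free 4-hydroxyl of 10 (acylketene capture by a phenol, as in the acetoacetylation of phenols with the parent dioxinone) while the 2-hydroxyl stays hydrogen-bonded to the benzyl ester, so the depside C–O bond is made without esterifying a 2,6-disubstituted benzoic acid.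

**Step 6**
Reactants: 12 benzyl 2-hydroxy-6-propyl-4-[(3,5,7-trioxododecanoyl)oxy]benzoate
Product: 14 benzyl 4-[(2,4-dihydroxy-6-pentylbenzoyl)oxy]-2-hydroxy-6-propylbenzoate, via cyclic aldol 13 (not isolated)
Conditions: Et3N (3 equiv), CH2Cl2 (0.05 M), 0 °C to rt; then 1 M aq. HCl, rt
Reagents that add atoms: none
Why: Triethylamine generates the C2 enolate flanked by the aryl ester and the C3 ketone, which adds to the C7 ketone to form the ring A C1–C6 bond and give aldol 13; E1cB loss of one molecule of water and enolization of the C3 and C5 carbonyls (ring C2 and C4) then deliver the aromatic resorcylate. The closest known reaction type is the base-mediated aldol aromatization of 3,5,7-triketo esters obtained by acylketene capture from diketo-dioxinones, the laboratory counterpart of tetraketide folding to orsellinate-type acids. Ring A closes in a 6-(enolendo)-exo-trig mode, which is geometrically favoured. No stereocenter survives, because the two stereocenters of 13 are erased on aromatization. The step needs chemoselectivity for C–C bond formation at the C7 ketone over expulsion of the ring-B phenoxide from C1, either by the C5 enol oxygen (lactonization to a 4-hydroxy-2-pyranone) or by C6 (Claisen closure to an acylphloroglucinol). The substrate secures this because C1 is the carbonyl of an enolized β-keto ester and thus a poor electrophile whereas C7 is a ketone carbonyl, and the conditions support it by using a non-nucleophilic amine in an aprotic solvent with no chelating divalent metal and no alcohol, aromatization making the aldol pathway irreversible.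

**Step 7**
Reactants: 14 benzyl 4-[(2,4-dihydroxy-6-pentylbenzoyl)oxy]-2-hydroxy-6-propylbenzoate
Product: 15 4-[(2,4-dihydroxy-6-pentylbenzoyl)oxy]-2-hydroxy-6-propylbenzoic acid
Conditions: H2 (1 atm), 10% Pd/C, EtOAc, rt
Reagents that add atoms: none
Why: Catalytic hydrogenolysis cleaves only the benzylic C–O bond of the ester and should leave the aryl ester, the phenols and both arenes untouched, the acid being isolated at room temperature to avoid decarboxylation.

**Compound list**
1 | 2,2,6-trimethyl-4H-1,3-dioxin-4-one | CC1=CC(=O)OC(C)(C)O1 | starting material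
2 | acetyl chloride | CC(=O)Cl | starting material
3 | lithium dienolate of 1 (lithium 2,2-dimethyl-6-methylidene-6H-1,3-dioxin-4-olate; formed in the flask) | C=C1C=C(O[Li])OC(C)(C)O1 | intermediate
4 | 2,2-dimethyl-6-(2-oxopropyl)-4H-1,3-dioxin-4-one | CC(=O)CC1=CC(=O)OC(C)(C)O1 | intermediate
5 | hexanoyl chloride | CCCCCC(=O)Cl | starting material
6 | dilithium dianion of 4 (formed in the flask) | C=C(O[Li])C=C1C=C(O[Li])OC(C)(C)O1 | intermediate
7 | 2,2-dimethyl-6-(2,4-dioxononyl)-4H-1,3-dioxin-4-one | CCCCCC(=O)CC(=O)CC1=CC(=O)OC(C)(C)O1 | intermediate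
8 | 5-propylbenzene-1,3-diol (divarinol) | CCCc1cc(O)cc(O)c1 | starting material
9 | 2,4-dihydroxy-6-propylbenzoic acid | CCCc1cc(O)cc(O)c1C(=O)O | intermediate
10 | benzyl 2,4-dihydroxy-6-propylbenzoate | CCCc1cc(O)cc(O)c1C(=O)OCc2ccccc2 | intermediate
11 | 3,5,7-trioxododec-1-en-1-one (acylketene; formed in the flask) | CCCCCC(=O)CC(=O)CC(=O)C=C=O | intermediate
12 | benzyl 2-hydroxy-6-propyl-4-[(3,5,7-trioxododecanoyl)oxy]benzoate | CCCCCC(=O)CC(=O)CC(=O)CC(=O)Oc1cc(O)c(C(=O)OCc2ccccc2)c(CCC)c1 | intermediate
13 | benzyl 2-hydroxy-4-[(2-hydroxy-4,6-dioxo-2-pentylcyclohexane-1-carbonyl)oxy]-6-propylbenzoate (cyclic aldol; diastereomer mixture; formed in the flask) | CCCCCC1(O)CC(=O)CC(=O)C1C(=O)Oc1cc(O)c(C(=O)OCc2ccccc2)c(CCC)c1 | intermediate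
14 | benzyl 4-[(2,4-dihydroxy-6-pentylbenzoyl)oxy]-2-hydroxy-6-propylbenzoate | CCCCCc1cc(O)cc(O)c1C(=O)Oc1cc(O)c(C(=O)OCc2ccccc2)c(CCC)c1 | intermediate
15 | 4-[(2,4-dihydroxy-6-pentylbenzoyl)oxy]-2-hydroxy-6-propylbenzoic acid | CCCCCc1cc(O)cc(O)c1C(=O)Oc1cc(O)c(C(=O)O)c(CCC)c1 | target

**Step count.** Total: 7 steps. Longest linear sequence: 5 steps (steps 1, 2, 5, 6, 7).

**Steps most likely to fail**

Step 6. Expulsion of the ring-B phenoxide from C1, through lactonization by the C5 enol oxygen or Claisen closure from C6, may outrun the C2-to-C7 aldol, and intermolecular acyl transfer may add to the loss. The fallback sets out from 7 and comes back at 15. The same aldol is run on 7 itself (Et3N, CH2Cl2, rt), where the C1–C3 unit is the dioxinone and carries no leaving group; this should give 7-hydroxy-2,2-dimethyl-5-pentyl-4H-1,3-benzodioxin-4-one F1. Benzylation (BnBr, K2CO3, acetone) gives 7-(benzyloxy)-2,2-dimethyl-5-pentyl-4H-1,3-benzodioxin-4-one F2. Saponification of the acetonide (KOH, aq. DMSO, 60 °C; then cold HCl) gives 4-(benzyloxy)-2-hydroxy-6-pentylbenzoic acid F3. Carbodiimide esterification with 10 (DCC, toluene, rt), selective for the unchelated 4-hydroxyl of 10, gives benzyl 4-{[4-(benzyloxy)-2-hydroxy-6-pentylbenzoyl]oxy}-2-hydroxy-6-propylbenzoate F4. Hydrogenolysis under the conditions of step 7 removes both benzyl groups and gives 15.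

Step 5. Cyclization of the acylketene onto its own C5 enol oxygen may be faster than addition of the weakly nucleophilic, ester-bearing phenol; acylation of the chelated 2-hydroxyl or thermal reversal of the aryl β-keto ester may also occur. The fallback sets out from 7 and comes back at 15. The ketene 11 is captured by allyl alcohol, a fast and unhindered nucleophile (PhMe, 110 °C), to give allyl 3,5,7-trioxododecanoate F5. This is aromatized in the same flask (Et3N, CH2Cl2) to allyl 2,4-dihydroxy-6-pentylbenzoate F6. Double benzylation (BnBr, K2CO3, DMF, 60 °C) gives allyl 2,4-bis(benzyloxy)-6-pentylbenzoate F7. Deallylation (Pd(PPh3)4, morpholine, THF, rt) gives 2,4-bis(benzyloxy)-6-pentylbenzoic acid F8. Mixed-anhydride esterification with 10 (trifluoroacetic anhydride, toluene, rt) gives benzyl 4-{[2,4-bis(benzyloxy)-6-pentylbenzoyl]oxy}-2-hydroxy-6-propylbenzoate F9. Hydrogenolysis under the conditions of step 7 removes the three benzyl groups and gives 15.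

Step 2. Proton transfer from the more acidic product to the dianion, O-acylation and double acylation may erode the conversion. The fallback sets out from 1 (through its dienolate 3) and comes back at 7, replacing dianion chemistry by soft enolization. Dienolate 3 is acylated with the benzotriazolide of mono-allyl malonate (THF, −78 °C) to give allyl 4-(2,2-dimethyl-4-oxo-4H-1,3-dioxin-6-yl)-3-oxobutanoate F10. C-acylation with 5 at the carbon between ester and ketone (MgCl2, pyridine, CH2Cl2, 0 °C) gives allyl 2-[(2,2-dimethyl-4-oxo-4H-1,3-dioxin-6-yl)acetyl]-3-oxooctanoate F11. Deallylation with spontaneous decarboxylation (Pd(PPh3)4, morpholine, THF, rt) should give 7.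

**Further compounds**
F1 | step 6 | 7-hydroxy-2,2-dimethyl-5-pentyl-4H-1,3-benzodioxin-4-one | CCCCCc1cc(O)cc2OC(C)(C)OC(=O)c12
F2 | step 6 | 7-(benzyloxy)-2,2-dimethyl-5-pentyl-4H-1,3-benzodioxin-4-one | CCCCCc1cc(OCc3ccccc3)cc2OC(C)(C)OC(=O)c12
F3 | step 6 | 4-(benzyloxy)-2-hydroxy-6-pentylbenzoic acid | CCCCCc1cc(OCc2ccccc2)cc(O)c1C(=O)O
F4 | step 6 | benzyl 4-{[4-(benzyloxy)-2-hydroxy-6-pentylbenzoyl]oxy}-2-hydroxy-6-propylbenzoate | CCCCCc1cc(OCc2ccccc2)cc(O)c1C(=O)Oc1cc(O)c(C(=O)OCc2ccccc2)c(CCC)c1
F5 | step 5 | allyl 3,5,7-trioxododecanoate | CCCCCC(=O)CC(=O)CC(=O)CC(=O)OCC=C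
F6 | step 5 | allyl 2,4-dihydroxy-6-pentylbenzoate | CCCCCc1cc(O)cc(O)c1C(=O)OCC=C
F7 | step 5 | allyl 2,4-bis(benzyloxy)-6-pentylbenzoate | CCCCCc1cc(OCc2ccccc2)cc(OCc2ccccc2)c1C(=O)OCC=C
F8 | step 5 | 2,4-bis(benzyloxy)-6-pentylbenzoic acid | CCCCCc1cc(OCc2ccccc2)cc(OCc2ccccc2)c1C(=O)O
F9 | step 5 | benzyl 4-{[2,4-bis(benzyloxy)-6-pentylbenzoyl]oxy}-2-hydroxy-6-propylbenzoate | CCCCCc1cc(OCc2ccccc2)cc(OCc2ccccc2)c1C(=O)Oc1cc(O)c(C(=O)OCc2ccccc2)c(CCC)c1
F10 | step 2 | allyl 4-(2,2-dimethyl-4-oxo-4H-1,3-dioxin-6-yl)-3-oxobutanoate | C=CCOC(=O)CC(=O)CC1=CC(=O)OC(C)(C)O1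
F11 | step 2 | allyl 2-[(2,2-dimethyl-4-oxo-4H-1,3-dioxin-6-yl)acetyl]-3-oxooctanoate | CCCCCC(=O)C(C(=O)OCC=C)C(=O)CC1=CC(=O)OC(C)(C)O1
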